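**Strategy.** Everything rests on cutting the E-trisubstituted alkene nearest the stereocentre, CH2–C(CH3)=CH–CH2CH2, into an alkyl chain, a methyl group and the four ring carbons of 2,3-dihydrofuran. The key step exploits this C=CH–CH2–CH2 unit: in one operation the Roche-ester-derived alkyl group and then a methyl group are attached to the oxygen-bearing sp2 carbon (C5) of the five-membered oxygen ring, which opens with full control of alkene geometry and releases a primary alcohol for a second, identical cycle. The precursor is silyl-protected (S)-5-iodo-2-methylpentan-1-ol, used as its organocopper. Furan coupling, a stereospecific aldol–elimination with an allyl tetronate and stearoylation complete the target.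

Key step: step 9

Remark 1: the exocyclic enol-lactone alkene of the target is read as E (chain on the side of ring carbon C4 and its acyloxy group). This is the less stable geometry, so it is made by a stereospecific anti-elimination from an erythro aldol adduct, not by an equilibrating condensation.
Remark 2: the enol oxygen is carried as an allyl ether and not as a methyl ether, because demethylation needs thiolate or hot halide, which can add reversibly to the ylidene lactone and relax it to the Z isomer.
Remark 3: (R)-Roche ester, silylated on oxygen and extended at the ester carbon, maps onto the (S) iodide 8 and the (S) centre of the target; the descriptor alternates on the way only because CIP priorities change. 3-Methyltetronic acid is taken as commercially available.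
Remark 4: the cuprate is assembled 1:1:1 from alkyllithium, copper salt and lithiated dihydrofuran, so that no second equivalent of the chiral alkyl group is spent as a dummy ligand.
Remark 5: 5-lithio-2,3-dihydrofuran 10 is not stored. Step 8 is carried out immediately before step 9 and, by the same procedure, once more immediately before step 11; each time the cold THF solution is cannulated into the copper reagent.

Step 1
Reactants: 1 methyl (R)-3-hydroxy-2-methylpropanoate
Product: 2 methyl (R)-3-((tert-butyldimethylsilyl)oxy)-2-methylpropanoate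
Conditions: TBSCl, imidazole, DMF, 0 °C → rt
Reagents that add atoms: tert-butyldimethylsilyl chloride, CC(C)(C)[Si](C)(C)Cl
Why: Imidazole-promoted silyl ether formation at the primary alcohol is fast and too weakly basic to touch the ester α-stereocentre.

Step 2
Reactants: 2 methyl (R)-3-((tert-butyldimethylsilyl)oxy)-2-methylpropanoate
Product: 3 (S)-3-((tert-butyldimethylsilyl)oxy)-2-methylpropan-1-ol
Conditions: i-Bu2AlH, CH2Cl2, −78 → 0 °C; aq potassium sodium tartrate (KNaC4H4O6) work-up
Reagents that add atoms: none
Why: Hydride reduction of the ester to the primary alcohol does not involve the stereocentre, whose descriptor becomes S only through the CIP priorities.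

Step 3
Reactants: 3 (S)-3-((tert-butyldimethylsilyl)oxy)-2-methylpropan-1-ol
Product: 4 (R)-3-((tert-butyldimethylsilyl)oxy)-2-methylpropanal
Conditions: (COCl)2, DMSO, CH2Cl2, −78 °C; Et3N, −78 → 0 °C; used crude
Reagents that add atoms: none
Why: Swern oxidation stops at the aldehyde at low temperature, and immediate use of the crude product avoids enolisation of the α-methyl centre.

Step 4
Reactants: 4 (R)-3-((tert-butyldimethylsilyl)oxy)-2-methylpropanal
Product: 5 ethyl (S,E)-5-((tert-butyldimethylsilyl)oxy)-4-methylpent-2-enoate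
Conditions: Ph3P=CHCO2Et, CH2Cl2, rt
Reagents that add atoms: ethyl (triphenylphosphoranylidene)acetate, CCOC(=O)C=P(c1ccccc1)(c1ccccc1)c1ccccc1
Why: Wittig olefination with the stabilised ylide is essentially neutral, so the α-stereocentre survives; the alkene geometry is of no consequence because the next step saturates it.

Step 5
Reactants: 5 ethyl (S,E)-5-((tert-butyldimethylsilyl)oxy)-4-methylpent-2-enoate
Product: 6 ethyl (S)-5-((tert-butyldimethylsilyl)oxy)-4-methylpentanoate
Conditions: H2 (1 atm), Pd/C, EtOAc, rt
Reagents that add atoms: none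
Why: Heterogeneous catalytic hydrogenation reduces the conjugated alkene while the ester and the silyl ether are inert in ethyl acetate.

Step 6
Reactants: 6 ethyl (S)-5-((tert-butyldimethylsilyl)oxy)-4-methylpentanoate
Product: 7 (S)-5-((tert-butyldimethylsilyl)oxy)-4-methylpentan-1-ol
Conditions: i-Bu2AlH, CH2Cl2, −78 → 0 °C; aq potassium sodium tartrate (KNaC4H4O6) work-up
Reagents that add atoms: none
Why: Hydride reduction of the ester with i-Bu2AlH gives the primary alcohol and leaves the silyl ether and the remote stereocentre alone.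

Step 7
Reactants: 7 (S)-5-((tert-butyldimethylsilyl)oxy)-4-methylpentan-1-ol
Product: 8 (S)-tert-butyl((5-iodo-2-methylpentyl)oxy)dimethylsilane
Conditions: I2, PPh3, imidazole, CH2Cl2, 0 °C → rt
Reagents that add atoms: iodine, II
Why: Appel-type iodination turns the primary alcohol into the iodide by SN2 displacement of the phosphonium-activated oxygen, and the imidazole buffer spares the silyl ether.

Step 8
Reactants: 9 2,3-dihydrofuran
Product: 10 5-lithio-2,3-dihydrofuran [(4,5-dihydrofuran-2-yl)lithium] as a THF solution
Conditions: t-BuLi, THF, −78 → 0 °C; solution kept cold under argon and used at once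
Reagents that add atoms: tert-butyllithium, [Li]C(C)(C)C
Why: α-Lithiation of a cyclic enol ether: the ring oxygen coordinates lithium and acidifies the adjacent sp2 C–H, so t-BuLi removes the C5 hydrogen selectively and the alkenyllithium persists in THF at 0 °C for the time needed.

Step 9
Reactants: 8 (S)-tert-butyl((5-iodo-2-methylpentyl)oxy)dimethylsilane, 10 5-lithio-2,3-dihydrofuran
Product: 14 (S,E)-9-((tert-butyldimethylsilyl)oxy)-4,8-dimethylnon-3-en-1-ol, via alkyllithium 11 (not isolated), via mixed alkyl(dihydrofuranyl)cuprate 12 (not isolated), via ring-opened alkenylcuprate 13 (not isolated)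
Conditions: 8, t-BuLi (2 equiv), Et2O–pentane, −78 °C; CuBr·SMe2, Me2S–Et2O, −78 → −40 °C; 10 in THF added by cannula, −78 °C → rt; MeI (excess), 0 °C → rt; aq NH4Cl–NH3
Reagents that add atoms: iodomethane, CI
Why: Iodine–lithium exchange and CuBr·SMe2 turn 8 into an alkylcopper that joins lithiated dihydrofuran 10 in the mixed cuprate 12; on warming, the alkyl group migrates from copper to the oxygen-bearing alkenyl carbon C5 of the ring, anti to the ring C5–O bond and with inversion at that sp2 carbon, the alkoxide leaves and the ring opens to cuprate 13, whose copper–carbon bond is then methylated by MeI with retention. The closest known reaction type is the 1,2-metallate rearrangement of α-alkoxyalkenyl cuprates from lithiated cyclic enol ethers, followed by electrophilic trapping of the alkenylcuprate. No ring is closed (the five-membered oxygen ring is opened) and no stereocentre is formed; the stereocentre of 8 lies four bonds from the reacting carbon and is not touched. The selectivity needed is alkene geometry: the ring holds C3 and oxygen cis across the double bond, so invertive migration leaves copper cis to the CH2CH2O arm and the incoming chain trans to it, and retentive methylation can give only the E alkene. Chemoselectivity follows from the order of events: tert-butyl iodide is destroyed by the second equivalent of t-BuLi before copper is added, the silyl ether is inert to the alkyllithium at −78 °C, and the lithium alkoxide is not methylated under these conditions.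

Step 10
Reactants: 14 (S,E)-9-((tert-butyldimethylsilyl)oxy)-4,8-dimethylnon-3-en-1-ol
Product: 15 tert-butyl{[(2S,6E)-9-iodo-2,6-dimethylnon-6-en-1-yl]oxy}dimethylsilane
Conditions: I2, PPh3, imidazole, CH2Cl2, 0 °C
Reagents that add atoms: iodine, II
Why: Appel-type iodination at the primary carbon is a clean SN2 process, and no allylic transposition is possible because the alkene is homoallylic to the leaving group.

Step 11
Reactants: 15 tert-butyl{[(2S,6E)-9-iodo-2,6-dimethylnon-6-en-1-yl]oxy}dimethylsilane, 10 5-lithio-2,3-dihydrofuran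
Product: 19 (3E,7E,12S)-13-((tert-butyldimethylsilyl)oxy)-4,8,12-trimethyltrideca-3,7-dien-1-ol, via homoallyllithium 16 (not isolated), via mixed homoallyl(dihydrofuranyl)cuprate 17 (not isolated), via ring-opened homoallyl-substituted alkenylcuprate 18 (not isolated)
Conditions: 15, t-BuLi (2 equiv), Et2O–pentane, −78 °C; CuBr·SMe2, Me2S–Et2O, −78 → −40 °C; 10 in THF added by cannula, −78 °C → rt; MeI (excess), 0 °C → rt; aq NH4Cl–NH3
Reagents that add atoms: iodomethane, CI
Why: This is the same 1,2-metallate rearrangement–methylation as step 9; the homoallyllithium does not cyclise at −78 °C (closure would need a tertiary carbanion), and invertive migration followed by retentive methylation again fixes an E-trisubstituted alkene without touching the existing alkene or the stereocentre.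

Step 12
Reactants: 19 (3E,7E,12S)-13-((tert-butyldimethylsilyl)oxy)-4,8,12-trimethyltrideca-3,7-dien-1-ol
Product: 20 tert-butyl{[(2S,6E,10E)-13-iodo-2,6,10-trimethyltrideca-6,10-dien-1-yl]oxy}dimethylsilane
Conditions: I2, PPh3, imidazole, CH2Cl2, 0 °C
Reagents that add atoms: iodine, II
Why: Appel-type iodination of the primary homoallylic alcohol, as in step 10.

Step 13
Reactants: 20 tert-butyl{[(2S,6E,10E)-13-iodo-2,6,10-trimethyltrideca-6,10-dien-1-yl]oxy}dimethylsilane, 21 3-bromofuran
Product: 23 tert-butyl{[(2S,6E,10E)-13-(furan-3-yl)-2,6,10-trimethyltrideca-6,10-dien-1-yl]oxy}dimethylsilane, via alkylzinc iodide 22 (not isolated)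
Conditions: Zn dust (activated with BrCH2CH2Br, Me3SiCl), THF, 40 °C; then 21, PdCl2(dppf) (cat.), THF, 50 °C
Reagents that add atoms: none
Why: Negishi cross-coupling: zinc insertion into the primary iodide gives an alkylzinc that tolerates the silyl ether and both alkenes, and the wide-bite-angle dppf ligand on palladium favours reductive elimination over β-hydride elimination in the sp3–sp2 coupling with the bromofuran.

Step 14
Reactants: 23 tert-butyl{[(2S,6E,10E)-13-(furan-3-yl)-2,6,10-trimethyltrideca-6,10-dien-1-yl]oxy}dimethylsilane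
Product: 24 (2S,6E,10E)-13-(furan-3-yl)-2,6,10-trimethyltrideca-6,10-dien-1-ol
Conditions: Bu4NF, THF, 0 °C → rt
Reagents that add atoms: none
Why: Fluoride-mediated desilylation cleaves the Si–O bond of the primary silyl ether under conditions to which the furan and the trisubstituted alkenes are inert.

Step 15
Reactants: 24 (2S,6E,10E)-13-(furan-3-yl)-2,6,10-trimethyltrideca-6,10-dien-1-ol
Product: 25 (2S,6E,10E)-13-(furan-3-yl)-2,6,10-trimethyltrideca-6,10-dienal
Conditions: Dess–Martin periodinane, pyridine, CH2Cl2, 0 °C → rt; used crude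
Reagents that add atoms: none
Why: Dess–Martin oxidation under pyridine buffer gives the α-methyl aldehyde without strong acid or base, so neither the furan nor the α-stereocentre is at risk when the aldehyde is used at once.

Step 16
Reactants: 26 4-hydroxy-3-methylfuran-2(5H)-one (3-methyltetronic acid)
Product: 27 3-methyl-4-(prop-2-en-1-yloxy)furan-2(5H)-one
Conditions: allyl alcohol, PPh3, DIAD, THF, 0 °C → rt
Reagents that add atoms: allyl alcohol, C=CCO
Why: Mitsunobu etherification alkylates the acidic enol at O4 with the phosphonium-activated allyl alcohol, giving the vinylogous allyl ester without C-alkylation.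

Step 17
Reactants: 27 3-methyl-4-(prop-2-en-1-yloxy)furan-2(5H)-one
Product: 28 trimethyl{[3-methyl-4-(prop-2-en-1-yloxy)furan-2-yl]oxy}silane
Conditions: Me3SiOTf, Et3N, Et2O, 0 °C; pentane extraction under argon; used at once
Reagents that add atoms: trimethylsilyl trifluoromethanesulfonate, C[Si](C)(C)OS(=O)(=O)C(F)(F)F
Why: Soft enolisation (silyl triflate and tertiary amine) silylates the carbonyl oxygen and removes the C5 proton, the standard entry to 2-silyloxyfuran donors for vinylogous Mukaiyama aldol reactions.

Step 18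
Reactants: 25 (2S,6E,10E)-13-(furan-3-yl)-2,6,10-trimethyltrideca-6,10-dienal, 28 trimethyl{[3-methyl-4-(prop-2-en-1-yloxy)furan-2-yl]oxy}silane
Product: 30 (5R)-5-[(1R,2S,6E,10E)-13-(furan-3-yl)-1-hydroxy-2,6,10-trimethyltrideca-6,10-dien-1-yl]-3-methyl-4-(prop-2-en-1-yloxy)furan-2(5H)-one (erythro adduct carried on together with its (5S,1'S) erythro twin), via trimethylsilyl ether 29 (not isolated)
Conditions: Bu4N[Ph3SiF2] (cat.), THF, −78 °C; then aq citric acid, 0 °C
Reagents that add atoms: none
Why: Fluoride-triggered vinylogous Mukaiyama aldol addition: the furanolate released from 28 attacks the aldehyde through C5, and the open transition state that keeps the developing alkoxide oxygen anti to the ring oxygen and the chain away from the C4 allyloxy group should give the erythro (5R,1'R and 5S,1'S) relationship; both new centres are temporary and only their relative configuration matters, while the low temperature protects the α-methyl centre of 25.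

Step 19
Reactants: 30 (5R)-5-[(1R,2S,6E,10E)-13-(furan-3-yl)-1-hydroxy-2,6,10-trimethyltrideca-6,10-dien-1-yl]-3-methyl-4-(prop-2-en-1-yloxy)furan-2(5H)-one
Product: 31 (5E)-5-[(2S,6E,10E)-13-(furan-3-yl)-2,6,10-trimethyltrideca-6,10-dien-1-ylidene]-3-methyl-4-(prop-2-en-1-yloxy)furan-2(5H)-one
Conditions: PPh3, DEAD, THF, −20 °C → rt
Reagents that add atoms: none
Why: Mitsunobu-type dehydration of a γ-(α-hydroxyalkyl)butenolide: the alcohol becomes an alkoxyphosphonium leaving group and the acidic C5–H is removed antiperiplanar to it (E2), which from the erythro adduct places the chain cis to C4 and so gives the E enol-lactone alkene, erasing both temporary stereocentres and leaving the allylic C2' centre untouched.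

Step 20
Reactants: 31 (5E)-5-[(2S,6E,10E)-13-(furan-3-yl)-2,6,10-trimethyltrideca-6,10-dien-1-ylidene]-3-methyl-4-(prop-2-en-1-yloxy)furan-2(5H)-one
Product: 32 (5E)-5-[(2S,6E,10E)-13-(furan-3-yl)-2,6,10-trimethyltrideca-6,10-dien-1-ylidene]-4-hydroxy-3-methylfuran-2(5H)-one
Conditions: Pd(PPh3)4 (cat.), morpholine, THF, rt, dark; cold pH 3 work-up; used at once
Reagents that add atoms: none
Why: Deallylation by allyl transfer on zerovalent palladium (Tsuji–Trost type): the tetronate is an excellent leaving group for π-allyl formation and morpholine captures the allyl unit, so the enol is freed at room temperature without thiolate, acid or heat that could isomerise the E alkene.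

Step 21
Reactants: 32 (5E)-5-[(2S,6E,10E)-13-(furan-3-yl)-2,6,10-trimethyltrideca-6,10-dien-1-ylidene]-4-hydroxy-3-methylfuran-2(5H)-one
Product: 33 (5E)-5-[(2S,6E,10E)-13-(furan-3-yl)-2,6,10-trimethyltrideca-6,10-dien-1-ylidene]-3-methyl-2-oxo-2,5-dihydrofuran-4-yl octadecanoate (target)
Conditions: stearoyl chloride, Et3N, CH2Cl2, 0 °C
Reagents that add atoms: octadecanoyl chloride (stearoyl chloride), CCCCCCCCCCCCCCCCCC(=O)Cl
Why: O-Acylation of the tetronic acid with the acid chloride and triethylamine gives the enol ester at O4, C-acylation being blocked by the C3 methyl group, and the cold, weakly basic conditions should keep the E alkene and the stereocentre.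

**Compound list**

1 | methyl (R)-3-hydroxy-2-methylpropanoate (Roche ester) | OC[C@@H](C)C(=O)OC | starting material
2 | methyl (R)-3-((tert-butyldimethylsilyl)oxy)-2-methylpropanoate | CC(C)(C)[Si](C)(C)OC[C@@H](C)C(=O)OC | intermediate
3 | (S)-3-((tert-butyldimethylsilyl)oxy)-2-methylpropan-1-ol | CC(C)(C)[Si](C)(C)OC[C@@H](C)CO | intermediate
4 | (R)-3-((tert-butyldimethylsilyl)oxy)-2-methylpropanal | CC(C)(C)[Si](C)(C)OC[C@@H](C)C=O | intermediate
5 | ethyl (S,E)-5-((tert-butyldimethylsilyl)oxy)-4-methylpent-2-enoate | CC(C)(C)[Si](C)(C)OC[C@@H](C)/C=C/C(=O)OCC | intermediate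
6 | ethyl (S)-5-((tert-butyldimethylsilyl)oxy)-4-methylpentanoate | CC(C)(C)[Si](C)(C)OC[C@@H](C)CCC(=O)OCC | intermediate
7 | (S)-5-((tert-butyldimethylsilyl)oxy)-4-methylpentan-1-ol | CC(C)(C)[Si](C)(C)OC[C@@H](C)CCCO | intermediate
8 | (S)-tert-butyl((5-iodo-2-methylpentyl)oxy)dimethylsilane | CC(C)(C)[Si](C)(C)OC[C@@H](C)CCCI | intermediate
9 | 2,3-dihydrofuran | C1CC=CO1 | starting material
10 | (4,5-dihydrofuran-2-yl)lithium (5-lithio-2,3-dihydrofuran), prepared and used as a THF solution | [Li]C1=CCCO1 | intermediate
11 | [(4S)-5-((tert-butyldimethylsilyl)oxy)-4-methylpentyl]lithium | CC(C)(C)[Si](C)(C)OC[C@@H](C)CCC[Li] | intermediate (not isolated)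
12 | lithium [(4S)-5-((tert-butyldimethylsilyl)oxy)-4-methylpentyl](4,5-dihydrofuran-2-yl)cuprate (monovalent copper) | CC(C)(C)[Si](C)(C)OC[C@@H](C)CCC[Cu-]C1=CCCO1.[Li+] | intermediate (not isolated)
13 | ring-opened cyclic lithium alkenyl(alkoxy)cuprate: copper bound to the alkenyl carbon carrying the (4S)-5-((tert-butyldimethylsilyl)oxy)-4-methylpentyl chain and to the terminal alkoxide oxygen (six-membered Cu–C=CH–CH2–CH2–O ring) | CC(C)(C)[Si](C)(C)OC[C@@H](C)CCCC1=CCCO[Cu-]1.[Li+] | intermediate (not isolated)
14 | (S,E)-9-((tert-butyldimethylsilyl)oxy)-4,8-dimethylnon-3-en-1-ol | CC(C)(C)[Si](C)(C)OC[C@@H](C)CCC/C(C)=C/CCO | intermediate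
15 | tert-butyl{[(2S,6E)-9-iodo-2,6-dimethylnon-6-en-1-yl]oxy}dimethylsilane | CC(C)(C)[Si](C)(C)OC[C@@H](C)CCC/C(C)=C/CCI | intermediate
16 | [(3E,8S)-9-((tert-butyldimethylsilyl)oxy)-4,8-dimethylnon-3-en-1-yl]lithium | CC(C)(C)[Si](C)(C)OC[C@@H](C)CCC/C(C)=C/CC[Li] | intermediate (not isolated)
17 | lithium [(3E,8S)-9-((tert-butyldimethylsilyl)oxy)-4,8-dimethylnon-3-en-1-yl](4,5-dihydrofuran-2-yl)cuprate (monovalent copper) | CC(C)(C)[Si](C)(C)OC[C@@H](C)CCC/C(C)=C/CC[Cu-]C1=CCCO1.[Li+] | intermediate (not isolated)
18 | ring-opened cyclic lithium alkenyl(alkoxy)cuprate: as 13, with the (3E,8S)-9-((tert-butyldimethylsilyl)oxy)-4,8-dimethylnon-3-en-1-yl chain on the copper-bearing alkenyl carbon | CC(C)(C)[Si](C)(C)OC[C@@H](C)CCC/C(C)=C/CCC1=CCCO[Cu-]1.[Li+] | intermediate (not isolated)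
19 | (3E,7E,12S)-13-((tert-butyldimethylsilyl)oxy)-4,8,12-trimethyltrideca-3,7-dien-1-ol | CC(C)(C)[Si](C)(C)OC[C@@H](C)CCC/C(C)=C/CC/C(C)=C/CCO | intermediate
20 | tert-butyl{[(2S,6E,10E)-13-iodo-2,6,10-trimethyltrideca-6,10-dien-1-yl]oxy}dimethylsilane | CC(C)(C)[Si](C)(C)OC[C@@H](C)CCC/C(C)=C/CC/C(C)=C/CCI | intermediate
21 | 3-bromofuran | Brc1ccoc1 | starting material
22 | [(3E,7E,12S)-13-((tert-butyldimethylsilyl)oxy)-4,8,12-trimethyltrideca-3,7-dien-1-yl]zinc iodide | CC(C)(C)[Si](C)(C)OC[C@@H](C)CCC/C(C)=C/CC/C(C)=C/CC[Zn]I | intermediate (not isolated)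
23 | tert-butyl{[(2S,6E,10E)-13-(furan-3-yl)-2,6,10-trimethyltrideca-6,10-dien-1-yl]oxy}dimethylsilane | CC(C)(C)[Si](C)(C)OC[C@@H](C)CCC/C(C)=C/CC/C(C)=C/CCc1ccoc1 | intermediate
24 | (2S,6E,10E)-13-(furan-3-yl)-2,6,10-trimethyltrideca-6,10-dien-1-ol | OC[C@@H](C)CCC/C(C)=C/CC/C(C)=C/CCc1ccoc1 | intermediate
25 | (2S,6E,10E)-13-(furan-3-yl)-2,6,10-trimethyltrideca-6,10-dienal | O=C[C@@H](C)CCC/C(C)=C/CC/C(C)=C/CCc1ccoc1 | intermediate
26 | 4-hydroxy-3-methylfuran-2(5H)-one (3-methyltetronic acid) | OC1=C(C)C(=O)OC1 | starting material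
27 | 3-methyl-4-(prop-2-en-1-yloxy)furan-2(5H)-one | C=CCOC1=C(C)C(=O)OC1 | intermediate
28 | trimethyl{[3-methyl-4-(prop-2-en-1-yloxy)furan-2-yl]oxy}silane | C=CCOc1coc(O[Si](C)(C)C)c1C | intermediate
29 | (5R)-5-[(1R,2S,6E,10E)-13-(furan-3-yl)-2,6,10-trimethyl-1-((trimethylsilyl)oxy)trideca-6,10-dien-1-yl]-3-methyl-4-(prop-2-en-1-yloxy)furan-2(5H)-one (erythro; drawn as one of the two erythro isomers) | C=CCOC1=C(C)C(=O)O[C@@H]1[C@H](O[Si](C)(C)C)[C@@H](C)CCC/C(C)=C/CC/C(C)=C/CCc1ccoc1 | intermediate (not isolated)
30 | (5R)-5-[(1R,2S,6E,10E)-13-(furan-3-yl)-1-hydroxy-2,6,10-trimethyltrideca-6,10-dien-1-yl]-3-methyl-4-(prop-2-en-1-yloxy)furan-2(5H)-one (erythro; its (5S,1'S) twin gives the same alkene) | C=CCOC1=C(C)C(=O)O[C@@H]1[C@H](O)[C@@H](C)CCC/C(C)=C/CC/C(C)=C/CCc1ccoc1 | intermediate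
31 | (5E)-5-[(2S,6E,10E)-13-(furan-3-yl)-2,6,10-trimethyltrideca-6,10-dien-1-ylidene]-3-methyl-4-(prop-2-en-1-yloxy)furan-2(5H)-one | C=CCOC1=C(C)C(=O)O/C1=C/[C@@H](C)CCC/C(C)=C/CC/C(C)=C/CCc1ccoc1 | intermediate
32 | (5E)-5-[(2S,6E,10E)-13-(furan-3-yl)-2,6,10-trimethyltrideca-6,10-dien-1-ylidene]-4-hydroxy-3-methylfuran-2(5H)-one | OC1=C(C)C(=O)O/C1=C/[C@@H](C)CCC/C(C)=C/CC/C(C)=C/CCc1ccoc1 | intermediate
33 | (5E)-5-[(2S,6E,10E)-13-(furan-3-yl)-2,6,10-trimethyltrideca-6,10-dien-1-ylidene]-3-methyl-2-oxo-2,5-dihydrofuran-4-yl octadecanoate | CCCCCCCCCCCCCCCCCC(=O)OC1=C(C)C(=O)O/C1=C/[C@@H](C)CCC/C(C)=C/CC/C(C)=C/CCc1ccoc1 | target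

**Step count**

Total: 21 steps; step 8, a reagent preparation, is performed afresh before each of its two uses (steps 9 and 11). Longest linear sequence: 18 steps (steps 1–7, 9–15 and 18–21, from Roche ester 1). Step 8 (from 2,3-dihydrofuran 9) and steps 16–17 (from 3-methyltetronic acid 26) are side branches.

**Steps most likely to fail**

1. Step 18. The fluoride-triggered addition may show too little preference for the erythro relationship, or the basic furanolate may enolise the α-methyl aldehyde and erode the stereocentre. The fallback sets out from 25 and 28 and changes both the activation and the sense of the elimination. Lewis-acid activation (BF3·OEt2, CH2Cl2, −78 °C; aq NaHCO3 work-up), non-basic and threo-selective for 2-silyloxyfurans, should give the threo adduct (5S)-5-[(1R,2S,6E,10E)-13-(furan-3-yl)-1-hydroxy-2,6,10-trimethyltrideca-6,10-dien-1-yl]-3-methyl-4-(prop-2-en-1-yloxy)furan-2(5H)-one F1 together with its (5R,1'S) twin. This is then dehydrated in the syn sense with 1-ethyl-3-(3-dimethylaminopropyl)carbodiimide and CuCl2 (cat.) in toluene at 60 °C, where the isourea nitrogen removes the C5 hydrogen on the same face as the leaving oxygen. Threo plus syn elimination again places the chain cis to C4, so the fallback rejoins the route at 31.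

2. Step 19. The elimination may lose stereospecificity by drifting through the furanolate (stepwise loss of the leaving group after deprotonation), or the phosphine may isomerise the product, in both cases towards the more stable Z alkene. The fallback sets out from 30 and gives up stereospecific elimination. Mesylation (MsCl, Et3N, CH2Cl2, 0 °C) gives (5R)-5-[(1R,2S,6E,10E)-13-(furan-3-yl)-1-(methylsulfonyloxy)-2,6,10-trimethyltrideca-6,10-dien-1-yl]-3-methyl-4-(prop-2-en-1-yloxy)furan-2(5H)-one F2. DBU then eliminates it deliberately to the thermodynamic (5Z)-5-[(2S,6E,10E)-13-(furan-3-yl)-2,6,10-trimethyltrideca-6,10-dien-1-ylidene]-3-methyl-4-(prop-2-en-1-yloxy)furan-2(5H)-one F3. Irradiation of F3 (350 nm, benzene) should set up a photostationary Z/E mixture, from which the E isomer is separated by chromatography and the Z isomer recycled. The fallback comes back to the route at 31.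

3. Step 9 (and its repeat, step 11). The alkyl group may fail to migrate cleanly: protonation of the organometallic, oxidative homocoupling of the cuprate, or incomplete capture of the alkenylcuprate by methyl iodide, which would leave a disubstituted alkene. The fallback sets out from 8 and builds the same alkene by carbometallation. Displacement of iodide with lithium acetylide–ethylenediamine (DMSO, rt) gives (S)-tert-butyldimethyl((2-methylhept-6-yn-1-yl)oxy)silane F4. Zirconium-catalysed methylalumination (Me3Al, Cp2ZrCl2 (cat.), CH2Cl2, rt) adds methyl and aluminium syn across the alkyne to give dimethyl[(1E,6S)-7-((tert-butyldimethylsilyl)oxy)-2,6-dimethylhept-1-en-1-yl]alane F5. Treatment with n-BuLi converts it into the alanate lithium butyl(dimethyl)[(1E,6S)-7-((tert-butyldimethylsilyl)oxy)-2,6-dimethylhept-1-en-1-yl]aluminate F6. Opening of ethylene oxide by F6 (THF, 0 °C) then gives the E homoallylic alcohol with retention, rejoining the route at 14.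

**Further compounds**

F1 | step 18 | (5S)-5-[(1R,2S,6E,10E)-13-(furan-3-yl)-1-hydroxy-2,6,10-trimethyltrideca-6,10-dien-1-yl]-3-methyl-4-(prop-2-en-1-yloxy)furan-2(5H)-one (threo) | C=CCOC1=C(C)C(=O)O[C@H]1[C@H](O)[C@@H](C)CCC/C(C)=C/CC/C(C)=C/CCc1ccoc1
F2 | step 19 | (5R)-5-[(1R,2S,6E,10E)-13-(furan-3-yl)-1-(methylsulfonyloxy)-2,6,10-trimethyltrideca-6,10-dien-1-yl]-3-methyl-4-(prop-2-en-1-yloxy)furan-2(5H)-one | C=CCOC1=C(C)C(=O)O[C@@H]1[C@H](OS(C)(=O)=O)[C@@H](C)CCC/C(C)=C/CC/C(C)=C/CCc1ccoc1
F3 | step 19 | (5Z)-5-[(2S,6E,10E)-13-(furan-3-yl)-2,6,10-trimethyltrideca-6,10-dien-1-ylidene]-3-methyl-4-(prop-2-en-1-yloxy)furan-2(5H)-one | C=CCOC1=C(C)C(=O)O/C1=C\[C@@H](C)CCC/C(C)=C/CC/C(C)=C/CCc1ccoc1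
F4 | step 9 | (S)-tert-butyldimethyl((2-methylhept-6-yn-1-yl)oxy)silane | CC(C)(C)[Si](C)(C)OC[C@@H](C)CCCC#C
F5 | step 9 | dimethyl[(1E,6S)-7-((tert-butyldimethylsilyl)oxy)-2,6-dimethylhept-1-en-1-yl]alane | CC(C)(C)[Si](C)(C)OC[C@@H](C)CCC/C(C)=C/[Al](C)C
F6 | step 9 | lithium butyl(dimethyl)[(1E,6S)-7-((tert-butyldimethylsilyl)oxy)-2,6-dimethylhept-1-en-1-yl]aluminate | CC(C)(C)[Si](C)(C)OC[C@@H](C)CCC/C(C)=C/[Al-](C)(C)CCCC.[Li+]
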